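**Plan**

- With the chain numbered C1 (guaiacyl CH2) to C7 (syringyl CH2), the C3 carbonyl, the C4 methylene and the C5 (R)-carbinol are read as the C=N carbon, C4 and C5 of a 2-isoxazoline; cleaving its N–O bond and hydrolysing the imine restores exactly this β-hydroxy ketone.
- Retrosynthesis: remove the two phenol benzyl groups; re-close N–O to the 3,5-disubstituted isoxazoline; cut C6–C7 (as a C6=C7 Wittig alkene) into an isoxazoline-5-carbaldehyde and a syringyl benzyl ylide; cut C3–C4 and C5–O into a dihydroferulyl nitrile oxide and allyl alcohol.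
- Forward: dihydroferulic acid is taken to the hydroximoyl chloride (steps 1–4). The isoxazoline, the only ring made, arises in step 5. Its CH2OH carbon becomes C6 and is joined to the syringyl fragment (steps 6–8) by oxidation and Wittig reaction (steps 9–10). Diimide, Raney Ni and Pd/C finish the route (steps 11–13).
- Stereochemistry: the single stereocentre C5 is set in step 5 by a zinc/(S,S)-diisopropyl tartrate template on the allylic alkoxide. It is 5S in the isoxazolinylmethanol and becomes 5R in the target only through the change in CIP ranking; no later step breaks a bond at C5.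

Key step: step 5

Assumption: the sense of induction known for this zinc/tartrate cycloaddition, in which the (R,R)-tartrate leads to 5R adducts, is taken to hold for a primary-alkyl nitrile oxide. The (S,S)-ester is therefore used; the configuration of 9 would be checked (Mosher ester) and the antipodal tartrate used if it proved opposite.

**Route**

Step 1
Reactants: 1 3-(4-hydroxy-3-methoxyphenyl)propanoic acid (dihydroferulic acid)
Product: 2 benzyl 3-[4-(benzyloxy)-3-methoxyphenyl]propanoate
Conditions: BnBr (2.3 equiv), K2CO3, DMF, 60 °C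
Reagents that add atoms: benzyl bromide, BrCc1ccccc1
Why: Williamson O-alkylation of the phenoxide and SN2 esterification of the carboxylate by benzyl bromide run together under K2CO3 in DMF, giving one fully benzylated compound whose ester is the aldehyde precursor.

Step 2
Reactants: 2 benzyl 3-[4-(benzyloxy)-3-methoxyphenyl]propanoate
Product: 3 3-[4-(benzyloxy)-3-methoxyphenyl]propanal
Conditions: i-Bu2AlH (1.1 equiv), CH2Cl2, −78 °C; MeOH, then aq. potassium sodium tartrate (KNaC4H4O6)
Reagents that add atoms: none
Why: Partial ester reduction with i-Bu2AlH at −78 °C should stop at the tetrahedral aluminium hemiacetal, which releases the aldehyde only on work-up, and the aryl benzyl ether is inert to the hydride.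

Step 3
Reactants: 3 3-[4-(benzyloxy)-3-methoxyphenyl]propanal
Product: 4 3-[4-(benzyloxy)-3-methoxyphenyl]propanal oxime (E/Z mixture)
Conditions: NH2OH·HCl, NaOAc, EtOH/H2O, rt
Reagents that add atoms: hydroxylamine hydrochloride, NO.Cl
Why: Oxime formation from an unhindered aldehyde is fast under acetate buffering, and the E/Z mixture is immaterial because both isomers converge in the next step.

Step 4
Reactants: 4 3-[4-(benzyloxy)-3-methoxyphenyl]propanal oxime
Product: 5 (Z)-3-[4-(benzyloxy)-3-methoxyphenyl]-N-hydroxypropanimidoyl chloride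
Conditions: NCS (1.05 equiv), DMF, 0 °C to rt; used crude
Reagents that add atoms: N-chlorosuccinimide, O=C1CCC(=O)N1Cl
Why: Chlorination of the aldoxime C–H with N-chlorosuccinimide in DMF (standard hydroximoyl chloride synthesis) should outpace ring chlorination of the dialkoxyarene at or below room temperature, and the sensitive aliphatic product is carried on without purification.

Step 5
Reactants: 5 (Z)-3-[4-(benzyloxy)-3-methoxyphenyl]-N-hydroxypropanimidoyl chloride; 6 allyl alcohol
Product: 9 [(5S)-3-{2-[4-(benzyloxy)-3-methoxyphenyl]ethyl}-4,5-dihydroisoxazol-5-yl]methanol, via allyloxy(ethyl)zinc 7 (not isolated), via nitrile oxide 8 (not isolated)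
Conditions: 6, Et2Zn (1.0 equiv), CHCl3, 0 °C; (S,S)-diisopropyl tartrate (1.0 equiv); Et2Zn (1.0 equiv); then 5 added slowly, 0 °C; aq. NH4Cl
Reagents that add atoms: none
Why: Allyloxy(ethyl)zinc 7 is bridged by the tartrate to a second ethylzinc unit, giving EtZn–O–CH(CO2i-Pr)–CH(CO2i-Pr)–O–Zn–OCH2CH=CH2; its EtZn–O terminus deprotonates the N–OH of 5, chloride passes to zinc, and nitrile oxide 8 is released on the metal next to the bound alkene, to which it adds in a concerted suprafacial [3+2] cycloaddition (dipole carbon to the terminal CH2 forming C3–C4, dipole oxygen to the internal carbon forming C5–O). The closest known reaction type is the diethylzinc/dialkyl tartrate-mediated asymmetric nitrile oxide cycloaddition to allyl alcohol, applied here to a primary-alkyl nitrile oxide. The 2-isoxazoline, the only ring formed, is closed by an intermolecular [3+2] cycloaddition in which both ring bonds form in the same step, not by cyclisation of a tethered chain. The C5 stereocentre is controlled by the (S,S)-tartrate, which ties dipole and dipolarophile to the two zinc atoms and exposes one alkene face, expected to give the 5S adduct. The step needs 5-regioselectivity, which is inherent to a monosubstituted alkene and reinforced by the alkoxide anchor, and facial selectivity, which the tartrate template supplies. It also needs cycloaddition to outrun furoxan dimerisation, which is secured by slow addition of 5 at 0 °C so that the nitrile oxide is only ever generated beside the zinc-bound alkene.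

Step 6
Reactants: 10 4-hydroxy-3,5-dimethoxybenzaldehyde (syringaldehyde)
Product: 11 4-(benzyloxy)-3,5-dimethoxybenzaldehyde
Conditions: BnBr, K2CO3, DMF, 60 °C
Reagents that add atoms: benzyl bromide, BrCc1ccccc1
Why: Williamson etherification; the phenoxide para to the formyl group forms readily and is alkylated cleanly by benzyl bromide.

Step 7
Reactants: 11 4-(benzyloxy)-3,5-dimethoxybenzaldehyde
Product: 12 [4-(benzyloxy)-3,5-dimethoxyphenyl]methanol
Conditions: NaBH4, MeOH, 0 °C
Reagents that add atoms: none
Why: Borohydride reduction of an aryl aldehyde to the benzylic alcohol is chemoselective and leaves the ethers untouched.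

Step 8
Reactants: 12 [4-(benzyloxy)-3,5-dimethoxyphenyl]methanol
Product: 13 [4-(benzyloxy)-3,5-dimethoxybenzyl]triphenylphosphonium bromide
Conditions: Ph3P·HBr, MeCN, reflux
Reagents that add atoms: triphenylphosphine hydrobromide, Br.c1ccc(cc1)P(c1ccccc1)c1ccccc1
Why: The electron-rich benzylic alcohol is ionised by the hydrobromide and captured by triphenylphosphine (direct phosphonium salt formation from a benzylic alcohol), which avoids isolating the labile alkoxy-substituted benzyl bromide.

Step 9
Reactants: 9 [(5S)-3-{2-[4-(benzyloxy)-3-methoxyphenyl]ethyl}-4,5-dihydroisoxazol-5-yl]methanol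
Product: 14 (5S)-3-{2-[4-(benzyloxy)-3-methoxyphenyl]ethyl}-4,5-dihydroisoxazole-5-carbaldehyde
Conditions: Dess–Martin periodinane, CH2Cl2, 0 °C to rt; aq. Na2S2O3/NaHCO3; used crude
Reagents that add atoms: none
Why: Dess–Martin oxidation takes the primary alcohol to the aldehyde under non-basic conditions that leave the C=N bond, the N–O bond and the C5 configuration untouched, and the aldehyde is used at once without chromatography.

Step 10
Reactants: 14 (5S)-3-{2-[4-(benzyloxy)-3-methoxyphenyl]ethyl}-4,5-dihydroisoxazole-5-carbaldehyde; 13 [4-(benzyloxy)-3,5-dimethoxybenzyl]triphenylphosphonium bromide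
Product: 16 (5S)-3-{2-[4-(benzyloxy)-3-methoxyphenyl]ethyl}-5-{2-[4-(benzyloxy)-3,5-dimethoxyphenyl]ethenyl}-4,5-dihydroisoxazole (E/Z mixture), via ylide 15 (not isolated)
Conditions: 13 (slight excess over base), KN(SiMe3)2, THF, −78 to 0 °C; then 14, −78 °C to rt
Reagents that add atoms: none
Why: Wittig olefination with the semi-stabilised benzylic ylide forms the C6=C7 bond at low temperature with no free amide base present, which should protect the α-alkoxy stereocentre, and the alkene geometry is irrelevant because the double bond is reduced next.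

Step 11
Reactants: 16 (5S)-3-{2-[4-(benzyloxy)-3-methoxyphenyl]ethyl}-5-{2-[4-(benzyloxy)-3,5-dimethoxyphenyl]ethenyl}-4,5-dihydroisoxazole
Product: 17 (5R)-3-{2-[4-(benzyloxy)-3-methoxyphenyl]ethyl}-5-{2-[4-(benzyloxy)-3,5-dimethoxyphenyl]ethyl}-4,5-dihydroisoxazole
Conditions: TsNHNH2 (excess, portionwise), NaOAc, DME/H2O, reflux
Reagents that add atoms: none
Why: Diimide reduction transfers hydrogen concertedly to the non-polar C=C bond and ignores the C=N, N–O and benzyl ether bonds, so the allylic C5–O bond is never exposed to a hydrogenolysis catalyst; the descriptor changes from S to R only because of CIP ranking.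

Step 12
Reactants: 17 (5R)-3-{2-[4-(benzyloxy)-3-methoxyphenyl]ethyl}-5-{2-[4-(benzyloxy)-3,5-dimethoxyphenyl]ethyl}-4,5-dihydroisoxazole
Product: 19 (5R)-1-[4-(benzyloxy)-3-methoxyphenyl]-7-[4-(benzyloxy)-3,5-dimethoxyphenyl]-5-hydroxyheptan-3-one, via hydroxy imine 18 (not isolated)
Conditions: H2 (1 atm), Raney Ni, B(OH)3, MeOH/H2O (5:1), rt
Reagents that add atoms: water, O
Why: Raney Ni hydrogenolysis of the isoxazoline N–O bond in boric acid-buffered aqueous methanol gives the β-hydroxy imine, which is hydrolysed in the flask to the β-hydroxy ketone before over-reduction or retro-aldol cleavage can intervene, with no bond at C5 involved.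

Step 13
Reactants: 19 (5R)-1-[4-(benzyloxy)-3-methoxyphenyl]-7-[4-(benzyloxy)-3,5-dimethoxyphenyl]-5-hydroxyheptan-3-one
Product: 20 (5R)-5-hydroxy-7-(4-hydroxy-3,5-dimethoxyphenyl)-1-(4-hydroxy-3-methoxyphenyl)heptan-3-one
Conditions: H2 (1 atm), Pd/C, EtOAc/MeOH, rt
Reagents that add atoms: none
Why: Hydrogenolysis of the two aryl benzyl ethers over Pd/C under neutral conditions leaves the aliphatic ketone, the secondary alcohol and the C5 stereocentre unchanged.

**Compound list**

1 | 3-(4-hydroxy-3-methoxyphenyl)propanoic acid (dihydroferulic acid) | COc1cc(CCC(=O)O)ccc1O | starting material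
2 | benzyl 3-[4-(benzyloxy)-3-methoxyphenyl]propanoate | COc1cc(CCC(=O)OCc2ccccc2)ccc1OCc1ccccc1 | intermediate
3 | 3-[4-(benzyloxy)-3-methoxyphenyl]propanal | COc1cc(CCC=O)ccc1OCc1ccccc1 | intermediate
4 | 3-[4-(benzyloxy)-3-methoxyphenyl]propanal oxime (E/Z mixture) | COc1cc(CCC=NO)ccc1OCc1ccccc1 | intermediate
5 | (Z)-3-[4-(benzyloxy)-3-methoxyphenyl]-N-hydroxypropanimidoyl chloride | COc1cc(CC/C(Cl)=N/O)ccc1OCc1ccccc1 | intermediate
6 | allyl alcohol | C=CCO | starting material
7 | allyloxy(ethyl)zinc (not isolated) | CC[Zn]OCC=C | intermediate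
8 | 3-[4-(benzyloxy)-3-methoxyphenyl]propanenitrile oxide (not isolated) | COc1cc(CCC#[N+][O-])ccc1OCc1ccccc1 | intermediate
9 | [(5S)-3-{2-[4-(benzyloxy)-3-methoxyphenyl]ethyl}-4,5-dihydroisoxazol-5-yl]methanol | OC[C@@H]1CC(CCc2ccc(OCc3ccccc3)c(OC)c2)=NO1 | intermediate
10 | 4-hydroxy-3,5-dimethoxybenzaldehyde (syringaldehyde) | COc1cc(C=O)cc(OC)c1O | starting material
11 | 4-(benzyloxy)-3,5-dimethoxybenzaldehyde | COc1cc(C=O)cc(OC)c1OCc1ccccc1 | intermediate
12 | [4-(benzyloxy)-3,5-dimethoxyphenyl]methanol | COc1cc(CO)cc(OC)c1OCc1ccccc1 | intermediate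
13 | [4-(benzyloxy)-3,5-dimethoxybenzyl]triphenylphosphonium bromide | COc1cc(C[P+](c2ccccc2)(c2ccccc2)c2ccccc2)cc(OC)c1OCc1ccccc1.[Br-] | intermediate
14 | (5S)-3-{2-[4-(benzyloxy)-3-methoxyphenyl]ethyl}-4,5-dihydroisoxazole-5-carbaldehyde | O=C[C@@H]1CC(CCc2ccc(OCc3ccccc3)c(OC)c2)=NO1 | intermediate
15 | [4-(benzyloxy)-3,5-dimethoxybenzylidene]triphenylphosphorane (not isolated) | COc1cc(C=P(c2ccccc2)(c2ccccc2)c2ccccc2)cc(OC)c1OCc1ccccc1 | intermediate
16 | (5S)-3-{2-[4-(benzyloxy)-3-methoxyphenyl]ethyl}-5-{2-[4-(benzyloxy)-3,5-dimethoxyphenyl]ethenyl}-4,5-dihydroisoxazole (E/Z mixture) | COc1cc(C=C[C@@H]2CC(CCc3ccc(OCc4ccccc4)c(OC)c3)=NO2)cc(OC)c1OCc1ccccc1 | intermediate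
17 | (5R)-3-{2-[4-(benzyloxy)-3-methoxyphenyl]ethyl}-5-{2-[4-(benzyloxy)-3,5-dimethoxyphenyl]ethyl}-4,5-dihydroisoxazole | COc1cc(CC[C@@H]2CC(CCc3ccc(OCc4ccccc4)c(OC)c3)=NO2)cc(OC)c1OCc1ccccc1 | intermediate
18 | (5R)-1-[4-(benzyloxy)-3-methoxyphenyl]-7-[4-(benzyloxy)-3,5-dimethoxyphenyl]-3-iminoheptan-5-ol (not isolated) | COc1cc(CCC(=N)C[C@H](O)CCc2cc(OC)c(OCc3ccccc3)c(OC)c2)ccc1OCc1ccccc1 | intermediate
19 | (5R)-1-[4-(benzyloxy)-3-methoxyphenyl]-7-[4-(benzyloxy)-3,5-dimethoxyphenyl]-5-hydroxyheptan-3-one | COc1cc(CCC(=O)C[C@H](O)CCc2cc(OC)c(OCc3ccccc3)c(OC)c2)ccc1OCc1ccccc1 | intermediate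
20 | (5R)-5-hydroxy-7-(4-hydroxy-3,5-dimethoxyphenyl)-1-(4-hydroxy-3-methoxyphenyl)heptan-3-one | COc1cc(CCC(=O)C[C@H](O)CCc2cc(OC)c(O)c(OC)c2)ccc1O | target

**Count**

Total steps: 13. Longest linear sequence: 10 steps (1, 2, 3, 4, 5, 9, 10, 11, 12, 13); the syringyl fragment (steps 6–8) joins at step 10.

**Steps most likely to fail**

Step 5. The flexible primary-alkyl nitrile oxide may be bound less rigidly by the zinc tartrate template, so facial selectivity could be insufficient or of the opposite sense, and furoxan dimerisation could compete with cycloaddition. The fallback sets out from 5, replaces reagent control by a chiral-pool dipolarophile, and returns at 14. The nitrile oxide is released from 5 with Et3N (slow addition, Et2O, rt) in the presence of (S)-2,2-dimethyl-4-vinyl-1,3-dioxolane. The allylic oxygen of this alkene directs the dipole anti (inside-alkoxy model), which should give mainly (5S)-3-{2-[4-(benzyloxy)-3-methoxyphenyl]ethyl}-5-[(4R)-2,2-dimethyl-1,3-dioxolan-4-yl]-4,5-dihydroisoxazole F1, freed of the minor syn isomer by chromatography. Aqueous acetic acid then removes the acetonide to give (1R)-1-[(5S)-3-{2-[4-(benzyloxy)-3-methoxyphenyl]ethyl}-4,5-dihydroisoxazol-5-yl]ethane-1,2-diol F2. Glycol cleavage with NaIO4 delivers aldehyde 14 directly, so step 9 is bypassed as well.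

Step 10. The α-alkoxy aldehyde may enolise and lose configuration at C5, or the isoxazoline may open by deprotonation at C4 and β-elimination of the ring oxygen, while the ylide is added. The fallback sets out from 9, with the nucleophile drawn from 12, avoids any carbonyl at C6, and returns at 17. Alcohol 12 is converted with SOCl2 into 4-(benzyloxy)-3,5-dimethoxybenzyl chloride F3 and then with Mg in THF into [4-(benzyloxy)-3,5-dimethoxybenzyl]magnesium chloride F4. Alcohol 9 is converted with Tf2O and 2,6-lutidine at −78 °C into [(5S)-3-{2-[4-(benzyloxy)-3-methoxyphenyl]ethyl}-4,5-dihydroisoxazol-5-yl]methyl trifluoromethanesulfonate F5. This triflate is coupled at once with F4 under CuBr·SMe2 catalysis at low temperature (displacement of a primary triflate by a Grignard reagent), forming the C6–C7 single bond and giving 17. Steps 9 to 11 are then not needed.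

Step 2. The aluminium hemiacetal may collapse before the quench, so that the ester is over-reduced to the primary alcohol and a mixture results. The fallback sets out from 2, uses a two-stage redox sequence, and returns at 3. Full reduction with LiAlH4 in THF at 0 °C gives 3-[4-(benzyloxy)-3-methoxyphenyl]propan-1-ol F6, which is oxidised to aldehyde 3 with TEMPO/PhI(OAc)2 in CH2Cl2.

**Further compounds**

F1 | step 5 | (5S)-3-{2-[4-(benzyloxy)-3-methoxyphenyl]ethyl}-5-[(4R)-2,2-dimethyl-1,3-dioxolan-4-yl]-4,5-dihydroisoxazole | CC1(C)OC[C@@H](O1)[C@@H]1CC(CCc2ccc(OCc3ccccc3)c(OC)c2)=NO1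
F2 | step 5 | (1R)-1-[(5S)-3-{2-[4-(benzyloxy)-3-methoxyphenyl]ethyl}-4,5-dihydroisoxazol-5-yl]ethane-1,2-diol | OC[C@@H](O)[C@@H]1CC(CCc2ccc(OCc3ccccc3)c(OC)c2)=NO1
F3 | step 10 | 4-(benzyloxy)-3,5-dimethoxybenzyl chloride | COc1cc(CCl)cc(OC)c1OCc1ccccc1
F4 | step 10 | [4-(benzyloxy)-3,5-dimethoxybenzyl]magnesium chloride | COc1cc(C[Mg]Cl)cc(OC)c1OCc1ccccc1
F5 | step 10 | [(5S)-3-{2-[4-(benzyloxy)-3-methoxyphenyl]ethyl}-4,5-dihydroisoxazol-5-yl]methyl trifluoromethanesulfonate | O=S(=O)(OC[C@@H]1CC(CCc2ccc(OCc3ccccc3)c(OC)c2)=NO1)C(F)(F)F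
F6 | step 2 | 3-[4-(benzyloxy)-3-methoxyphenyl]propan-1-ol | COc1cc(CCCO)ccc1OCc1ccccc1
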